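**Retrosynthetic overview**
- Target ⇒ bis(O-benzyl) ether ⇒ aryl Grignard plus a spiro-oxirane. The oxirane CH2 becomes the benzylic CH2 and the oxirane O becomes the tertiary OH.
- Spiro-oxirane ⇒ triol (1,2-diol to oxirane) ⇒ reductive opening of a cis-fused furo[3,4-c]furan lactol.
- Lactol ⇒ cinnamaldehyde plus dihydroxyacetone in one operation. Oxa-Michael and aldol (the C8–C8' bond) close ring A, the oxolane that is kept. Hemiacetalisation closes ring B, which is sacrificial and fixes the quaternary carbinol. One amine catalyst sets all three stereocentres.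
- Enal ⇒ O-benzylvanillin plus a two-carbon Wittig reagent. Grignard ⇒ 4-bromoguaiacol.
- Ring order: A and B together, B reopened in the same pot, then oxirane ring C closed and opened by the aryl nucleophile.

Assumption: the SMILES is read as (3R,4S,5R), with aryl trans to CH2OH and CH2OH trans to the tertiary OH (olivil relative configuration); the commercial amine catalyst is not counted as a step.

**Step 1**
Reactants: 1 4-(benzyloxy)-3-methoxybenzaldehyde (O-benzylvanillin); 2 (triphenylphosphoranylidene)acetaldehyde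
Product: 3 (E)-3-[4-(benzyloxy)-3-methoxyphenyl]prop-2-enal
Conditions: 2 (1.05 equiv), toluene, 90 °C, 16 h
Reagents that add atoms: (triphenylphosphoranylidene)acetaldehyde 2, O=CC=P(c1ccccc1)(c1ccccc1)c1ccccc1
Why: Wittig olefination with a stabilised formyl ylide is E-selective, and using barely more than one equivalent limits double homologation; no stereocentre is formed.

**Step 2**
Reactants: 3 (E)-3-[4-(benzyloxy)-3-methoxyphenyl]prop-2-enal; 4 1,3-dihydroxyacetone dimer [2,5-bis(hydroxymethyl)-1,4-dioxane-2,5-diol]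
Product: 8 (3S,4S,5R)-5-[4-(benzyloxy)-3-methoxyphenyl]-3,4-bis(hydroxymethyl)oxolan-3-ol, via dihydroxyacetone monomer 5 (not isolated), via oxolane carbaldehyde 6 (not isolated), via bicyclic lactol 7 (not isolated)
Conditions: 4 (1.0 equiv of dimer), (R)-2-[diphenyl(trimethylsilyloxy)methyl]pyrrolidine (20 mol %), PhCO2H (20 mol %), CHCl3, rt, 72 h; then MeOH, NaBH4, 0 °C, 30 min
Reagents that add atoms: 1,3-dihydroxyacetone dimer 4, OCC1(O)COC(O)(CO)CO1
Why: Iminium–enamine domino oxa-Michael/aldol/hemiacetalisation (a known reaction type for enals with dihydroxyacetone dimer), in which the (R)-catalyst shields one face of the E-iminium so the OH of 5 adds to give the (R)-ArCH–O centre, the enamine attacks the ketone from the same open face to close ring A with CHO trans to aryl, only the reversible-aldol epimer with CH2OH cis to CHO can drop into the cis-fused lactol 7 (ring B) and so fixes the tertiary carbinol, and NaBH4 then reduces 7 through its open form without touching a stereocentre.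

**Step 3**
Reactants: 8 (3S,4S,5R)-5-[4-(benzyloxy)-3-methoxyphenyl]-3,4-bis(hydroxymethyl)oxolan-3-ol
Product: 10 [(3S,6R,7S)-6-[4-(benzyloxy)-3-methoxyphenyl]-1,5-dioxaspiro[2.4]heptan-7-yl]methanol, via primary tosylate 9 (not isolated)
Conditions: Bu2SnO (5 mol %), TsCl (1.05 equiv), Et3N (1.2 equiv), CH2Cl2, 0 °C to rt; then MeOH, K2CO3 (3 equiv), 0 °C, 1 h
Reagents that add atoms: p-toluenesulfonyl chloride, Cc1ccc(cc1)S(=O)(=O)Cl (its atoms stay in 9 only and leave again on ring closure)
Why: Stannylene-acetal-directed monotosylation picks the primary OH of the 1,2-diol over the isolated primary OH, the adjacent tertiary alkoxide then closes the oxirane by 3-exo-tet Williamson displacement faster than the remote OH can attack (5-exo at a neopentyl carbon), and no C–O bond at a stereocentre is broken, so the configuration is retained.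

**Step 4**
Reactants: 11 4-bromo-2-methoxyphenol
Product: 12 1-(benzyloxy)-4-bromo-2-methoxybenzene
Conditions: BnBr (1.1 equiv), K2CO3, acetone, reflux, 6 h
Reagents that add atoms: benzyl bromide, BrCc1ccccc1
Why: Williamson ether synthesis on the phenoxide; no stereocentre is involved.

**Step 5**
Reactants: 10 [(3S,6R,7S)-6-[4-(benzyloxy)-3-methoxyphenyl]-1,5-dioxaspiro[2.4]heptan-7-yl]methanol; 12 1-(benzyloxy)-4-bromo-2-methoxybenzene
Product: 14 (3R,4S,5R)-5-[4-(benzyloxy)-3-methoxyphenyl]-3-{[4-(benzyloxy)-3-methoxyphenyl]methyl}-4-(hydroxymethyl)oxolan-3-ol, via arylmagnesium bromide 13 (not isolated)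
Conditions: 12 (3.2 equiv), Mg turnings, THF, 45 °C; then CuI (copper monoiodide, 15 mol %), −30 °C, 10 in THF, −30 to 0 °C, 3 h; sat. aq NH4Cl
Reagents that add atoms: aryl bromide 12, COc1cc(Br)ccc1OCc1ccccc1; magnesium, [Mg] (stays in 13 only)
Why: Copper-catalysed SN2 opening of a 2,2-disubstituted epoxide by an aryl Grignard occurs at the unsubstituted CH2 (one equivalent of 13 is spent on the free OH), and the C–O bond at the quaternary carbon is untouched, so the tertiary alcohol keeps its configuration.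

**Step 6**
Reactants: 14 (3R,4S,5R)-5-[4-(benzyloxy)-3-methoxyphenyl]-3-{[4-(benzyloxy)-3-methoxyphenyl]methyl}-4-(hydroxymethyl)oxolan-3-ol
Product: 15 (3R,4S,5R)-5-(4-hydroxy-3-methoxyphenyl)-3-[(4-hydroxy-3-methoxyphenyl)methyl]-4-(hydroxymethyl)oxolan-3-ol
Conditions: H2 (1 atm), 10% Pd/C, EtOAc–EtOH 4:1, rt, about 1.5 h, stopped by LC control at full O-debenzylation; acid-free work-up
Reagents that add atoms: none
Why: Catalytic hydrogenolysis of aryl benzyl ethers in neutral solvent is much faster than cleavage of the cyclic benzylic C–O bond, and excluding acid prevents ionisation at ArCH–O (epimerisation or cyclisation onto the second arene), so all three stereocentres survive.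

**Compound list**
1 | 4-(benzyloxy)-3-methoxybenzaldehyde | COc1cc(C=O)ccc1OCc1ccccc1 | starting material
2 | (triphenylphosphoranylidene)acetaldehyde | O=CC=P(c1ccccc1)(c1ccccc1)c1ccccc1 | starting material
3 | (E)-3-[4-(benzyloxy)-3-methoxyphenyl]prop-2-enal | COc1cc(/C=C/C=O)ccc1OCc1ccccc1 | intermediate
4 | 1,3-dihydroxyacetone dimer, 2,5-bis(hydroxymethyl)-1,4-dioxane-2,5-diol | OCC1(O)COC(O)(CO)CO1 | starting material
5 | 1,3-dihydroxyacetone (monomer) | OCC(=O)CO | intermediate (not isolated)
6 | (2R,3S,4S)-2-[4-(benzyloxy)-3-methoxyphenyl]-4-hydroxy-4-(hydroxymethyl)oxolane-3-carbaldehyde | OC[C@]1(O)CO[C@@H](c2ccc(OCc3ccccc3)c(OC)c2)[C@@H]1C=O | intermediate (not isolated)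
7 | (3aR,6R,6aS)-6-[4-(benzyloxy)-3-methoxyphenyl]tetrahydro-1H,3H-furo[3,4-c]furan-1,3a(4H)-diol, cis-fused, aryl exo, anomer mixture at C1 | O1C[C@]2(O)CO[C@@H](c3ccc(OCc4ccccc4)c(OC)c3)[C@@H]2C1O | intermediate (not isolated)
8 | (3S,4S,5R)-5-[4-(benzyloxy)-3-methoxyphenyl]-3,4-bis(hydroxymethyl)oxolan-3-ol | OC[C@]1(O)CO[C@@H](c2ccc(OCc3ccccc3)c(OC)c2)[C@@H]1CO | intermediate
9 | [(3R,4S,5R)-5-[4-(benzyloxy)-3-methoxyphenyl]-3-hydroxy-4-(hydroxymethyl)oxolan-3-yl]methyl 4-methylbenzenesulfonate | Cc1ccc(cc1)S(=O)(=O)OC[C@]1(O)CO[C@@H](c2ccc(OCc3ccccc3)c(OC)c2)[C@@H]1CO | intermediate (not isolated)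
10 | [(3S,6R,7S)-6-[4-(benzyloxy)-3-methoxyphenyl]-1,5-dioxaspiro[2.4]heptan-7-yl]methanol (oxirane O trans, oxirane CH2 cis to CH2OH) | C1[C@]2(O1)CO[C@@H](c3ccc(OCc4ccccc4)c(OC)c3)[C@@H]2CO | intermediate
11 | 4-bromo-2-methoxyphenol | COc1cc(Br)ccc1O | starting material
12 | 1-(benzyloxy)-4-bromo-2-methoxybenzene | COc1cc(Br)ccc1OCc1ccccc1 | intermediate
13 | [4-(benzyloxy)-3-methoxyphenyl]magnesium bromide | COc1cc([Mg]Br)ccc1OCc1ccccc1 | intermediate (not isolated)
14 | (3R,4S,5R)-5-[4-(benzyloxy)-3-methoxyphenyl]-3-{[4-(benzyloxy)-3-methoxyphenyl]methyl}-4-(hydroxymethyl)oxolan-3-ol | COc1cc(C[C@]2(O)CO[C@@H](c3ccc(OCc4ccccc4)c(OC)c3)[C@@H]2CO)ccc1OCc1ccccc1 | intermediate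
15 | (3R,4S,5R)-5-(4-hydroxy-3-methoxyphenyl)-3-[(4-hydroxy-3-methoxyphenyl)methyl]-4-(hydroxymethyl)oxolan-3-ol | COc1cc(C[C@]2(O)CO[C@@H](c3ccc(O)c(OC)c3)[C@@H]2CO)ccc1O | target

**Step count and risks**
Total step count: 6. Longest linear sequence: 5 (steps 1, 2, 3, 5, 6).

Steps most likely to fail:

**Step 2.** The para-alkoxy group makes the iminium of 3 a weak acceptor and shifts the reversible oxa-Michael equilibrium backwards. Conversion may therefore be low, or the ee may erode.
- The fallback sets out from 4 and comes back at 8.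
- The cascade is run on the electronically neutral, commercial 4-acetoxy-3-methoxycinnamaldehyde F1 with the same catalyst, giving the acetoxy lactol F2.
- F2 is reduced in the pot to the triol acetate F3.
- K2CO3 in MeOH frees the phenol triol F4.
- BnBr/K2CO3 in acetone then alkylates only the phenol to give 8. Any acetate lost during the borohydride stage converges on the same product.

**Step 3.** The cis CH2OH can displace the tosylate (5-exo) to give a dead-end 3,7-dioxabicyclo[3.3.0]octane, and the tosylation may not fully distinguish the two primary alcohols.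
- The fallback sets out from 8 and comes back at 10.
- Lipase CAL-B with vinyl acetate in MTBE acetylates the less hindered, non-neopentyl primary OH to give the monoacetate F5.
- Bu2SnO-catalysed tosylation gives the acetate tosylate F6.
- NaH in THF closes the oxirane with the competing nucleophile masked, giving the epoxy acetate F7.
- K2CO3 in MeOH then removes the acetate to give 10.

**Step 5.** Magnesium halide can turn the hindered spiro-epoxide into a bromohydrin. That species may then close onto the neighbouring alkoxide or rearrange to an aldehyde before aryl transfer occurs.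
- The fallback sets out from 10 (with 12) and comes back at 14.
- It is a reductive cross-electrophile coupling that uses no basic organometal: NiCl2(dme), 2,2'-bipyridine, NaI, Et3N·HCl, Mn powder, DMPU, rt.
- Iodide opens 10 at the CH2 to the iodohydrin F8.
- The C–I bond of F8 is joined to the aryl–nickel species formed from 12, giving 14 directly.

**Further compounds**
F1 | step 2 | (E)-4-acetoxy-3-methoxycinnamaldehyde | CC(=O)Oc1ccc(/C=C/C=O)cc1OC
F2 | step 2 | acetoxy lactol, analogue of 7 with OAc in place of OBn | O1C[C@]2(O)CO[C@@H](c3ccc(OC(C)=O)c(OC)c3)[C@@H]2C1O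
F3 | step 2 | 4-[(2R,3S,4S)-4-hydroxy-3,4-bis(hydroxymethyl)oxolan-2-yl]-2-methoxyphenyl acetate | OC[C@]1(O)CO[C@@H](c2ccc(OC(C)=O)c(OC)c2)[C@@H]1CO
F4 | step 2 | (3S,4S,5R)-5-(4-hydroxy-3-methoxyphenyl)-3,4-bis(hydroxymethyl)oxolan-3-ol | OC[C@]1(O)CO[C@@H](c2ccc(O)c(OC)c2)[C@@H]1CO
F5 | step 3 | [(2R,3S,4S)-2-[4-(benzyloxy)-3-methoxyphenyl]-4-hydroxy-4-(hydroxymethyl)oxolan-3-yl]methyl acetate | OC[C@]1(O)CO[C@@H](c2ccc(OCc3ccccc3)c(OC)c2)[C@@H]1COC(C)=O
F6 | step 3 | [(2R,3S,4R)-2-[4-(benzyloxy)-3-methoxyphenyl]-4-hydroxy-4-(tosyloxymethyl)oxolan-3-yl]methyl acetate | Cc1ccc(cc1)S(=O)(=O)OC[C@]1(O)CO[C@@H](c2ccc(OCc3ccccc3)c(OC)c2)[C@@H]1COC(C)=O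
F7 | step 3 | [(3S,6R,7S)-6-[4-(benzyloxy)-3-methoxyphenyl]-1,5-dioxaspiro[2.4]heptan-7-yl]methyl acetate | C1[C@]2(O1)CO[C@@H](c3ccc(OCc4ccccc4)c(OC)c3)[C@@H]2COC(C)=O
F8 | step 5 | (3R,4S,5R)-5-[4-(benzyloxy)-3-methoxyphenyl]-4-(hydroxymethyl)-3-(iodomethyl)oxolan-3-ol | IC[C@]1(O)CO[C@@H](c2ccc(OCc3ccccc3)c(OC)c2)[C@@H]1CO
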